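# Proposed total synthesis of the target (41)

## Analysis of the target

The target (41) is built from two bicyclic halves joined by a CH2–CH2 linker: a trans-fused perhydro-1-benzoxepine (oxepane ring A on cyclohexane ring B) and a cis-fused octalin (cyclohexene ring C on cyclohexane ring D). It has nine stereocenters. Five lie in the A/B half: the ring A carbinol CH–OH next to the gem-dimethyl ether carbon, and in ring B the ether methine, the methyl-bearing quaternary carbon, the linker-bearing methine and the tertiary carbinol. Four lie in the C/D half: the two ring-fusion methines, the ring D tertiary carbinol and the ring C carbon that carries OOH. In ring B the two methyl groups are axial and syn to each other, while the ether oxygen, the oxepane chain, the linker and the tertiary hydroxyl are equatorial; in ring C the hydroperoxide sits on the face that also carries the two bonds to ring D. The halves are too far apart to control one another, so each must be made in absolute configuration on its own and then joined. The secondary allylic hydroperoxide is the most fragile group (reduction, base-induced loss of water, radical chemistry) and must be introduced last; the tetrasubstituted alkene and the two tertiary alcohols restrict the use of strong acid. The hard points are the quaternary carbon flanked by three stereocenters, the 1,3-diaxial methyl pair, the seven-membered ether, and the regio- and face-selective placement of OOH. The strategy rests on ring B: its four contiguous carbons CH–O, C(CH3)(oxepane chain), CH(linker) and C(OH)CH3 map onto C4, C3, C2 and C1 of a 4-silyloxy-3-methylcyclohex-2-enone, to which only two carbon–carbon bonds must be added, at the β- and the α-carbon.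

## Retrosynthetic reasoning

41 to 40. The C–OOH bond on ring C is cut first. An ene-type photooxygenation of the trisubstituted alkene 40 forms this bond and at the same time moves the double bond into the tetrasubstituted position, so the peroxide never meets another reagent. Because the ene reaction is suprafacial, the configuration of the new C–O carbon is relayed from the allylic methine of 40.

40 to 36 (through 39, 38, 37). The vinylic methyl group and the ring C double bond are traced back to a ketone: enol triflate 38 and a methyl cross-coupling give 39, and desilylation gives 40. Ketone 36 is preferred because its α-methine can be equilibrated, which fixes the stereocenter that later steers the ene reaction, and because the less substituted enol triflate forms under kinetic control.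

36 to 21 and 33 (through 34). The central C–C bond of the ethylene linker is cut. A primary radical from iodide 21 adds to the exocyclic methylene of dienone 33. This cut is chosen because both fragments then end in a single carbon at a congested position, and a radical addition tolerates that congestion better than a polar alkylation next to a quaternary carbon. The extra ring double bond of 33 is a regiochemical device for making 33 and is hydrogenated afterwards.

21 to 18 (through 20, 19). The iodomethyl group and the formate of 21 both arise from one fragmentation of lactol 20. The β-scission removes the carboxyl carbon of the original acetate arm and leaves the tertiary alcohol protected. Lactol 20 comes from lactone 19, the oxidation product of diol 18.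

18 to 15 (through 17, 16). The ring B tertiary carbinol is cut at its methyl C–H and C–O bonds back to ketone 15. Direct methyl addition to 15 would come from the equatorial side and give the wrong epimer, so the carbon is introduced first (methylenation to 16) and the oxygen second (epoxide 17), followed by hydride opening. The syn-axial quaternary methyl then directs the oxygen into the equatorial position.

15 to 11 (through 14, 13, 12). The ring A ether bond between oxygen and the gem-dimethyl carbon is cut. Epoxide 12, made by catalyst-controlled epoxidation of the prenyl-type alkene of 11, carries the carbinol configuration; after desilylation to 13 the ring B hydroxyl opens it at the tertiary carbon to give 14.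

11 to 5, 7 and 8. The two bonds at the quaternary carbon and its neighbour are cut together. Enone 5 receives the homoprenyl group from 7 at the β-carbon, and the resulting enolate is alkylated by 8. The silyloxy stereocenter of 5 controls both new centers, and the ketone that remains is the handle for the tertiary carbinol.

5 to 1, and 7 to 6. Enone 5 is reached by γ-oxygenation of 1 through dienyl acetate 2, resolution of alcohol 3 to 4 and silylation. Grignard reagent 7 comes from bromide 6.

33 to 23 and 24 (through 30 to 25). The exocyclic methylene of 33 is removed to give enone 30. Its tertiary carbinol is traced through 29, 28 and 27 to the ketone of 26 and 25 by the same methylenation–epoxidation–hydride logic, and its enone to the silyl enol ether of 25. Cycloadduct 25 is cut at the two new ring C bonds into diene 23 (from 22) and enone 24, which sets the cis ring fusion in one step.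

## Alternatives that were turned down

Alternative 1: Here the oxepene double bond of A1 (the future CH(OH)–CH2 unit of ring A) is disconnected. In the forward sense the allyl/1,1-dimethylallyl ether diene A2 is closed with the second-generation Grubbs catalyst, with loss of ethylene. In its favour, metathesis leaves no doubt about ring size, and on that point it is stronger than the acid-mediated epoxide opening used here, which has a six-membered competitor. Against it: A2 needs a tertiary allylic ether on a hindered secondary alcohol beside the quaternary carbon, an etherification that competes with elimination and allylic transposition. The quaternary carbon itself must be set by a separate asymmetric allylation. After ring closure the ring A carbinol still needs an epoxidation and a regioselective hydride opening whose facial outcome depends on the substrate alone. Finally, A1 carries only a ketone next to the quaternary carbon, so the linker methine and the tertiary carbinol of ring B remain to be built. The chosen route forms the quaternary carbon, its neighbour and both appendages in one flask and takes the ring A carbinol configuration from a catalyst; it pays for this with the regiochemical risk of the ether closure.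

Alternative 2: This plan cuts the ring-fusion bond and the CH2–CH(O) bond of ring C in A3. The forward step is an intramolecular Diels–Alder reaction of the tethered silyloxydiene–vinyl ketone A4 under a chiral oxazaborolidinium Lewis acid. It closes rings C and D and sets three stereocenters in one catalytic step. That is clearly shorter than the eight steps spent on 33 here, and it places the oxygen at the future hydroperoxide carbon with defined configuration instead of relying on a late ene reaction; on both points it is stronger. Against it: in A3 the ring C double bond ends in a CH at the carbon that must carry the linker, and attaching a chain to that vinylic position needs oxidation-state detours. The silyl ether would finally have to become a hydroperoxide with retention, for which no dependable method exists. The ring D ketone must be turned into the tertiary carbinol with its oxygen on the convex face, which again needs the three-step methylenation sequence. A4 is an acid-sensitive acyclic diene whose enol ether geometry must be controlled. The chosen route offers instead a right half that arrives as an exocyclic enone ready for the union, and it spends its key step on the more congested left half, which Alternative 2 leaves open.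

Alternative 3: The bond between the gem-dimethyl carbon and the ring-fusion methine of A5 is disconnected. Forward, Fe(acac)3 and PhSiH3 transfer a hydrogen atom to the isopropenyl group of enone A6, and the tertiary radical adds to the enone β-carbon to close ring D cis onto ring C. It makes the most hindered bond of the right half intramolecularly and under neutral conditions. It also delivers an α-(silyloxymethyl) ketone that is one elimination away from an exocyclic enone of the kind used here as 33, so it fits the same union. On the construction of the quaternary centre it is stronger than the intermolecular cycloaddition at the neopentyl β-carbon of 24. Against it: A6 must already hold the ring stereocenter and the fully substituted silyloxy carbon in a defined 1,2-relationship that no ring enforces. The 2,4-disubstituted enone is long to make. The radical can be reduced before it cyclises, and the configuration of the two new centers rests on the substrate alone. The chosen route instead takes its right-half stereocenters from one catalytic cycloaddition and two sterically guided epoxidations, and keeps the main risk in a single step on ring B.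

Key step: step 6

## Assumptions

- Lipase (step 3): it is assumed that the enzyme acetylates the (R)-enantiomer of 3 (the methyl-bearing sp2 carbon acting as the larger substituent), so that (S)-4 remains. If the sense is the opposite, the (S)-acetate is collected and methanolysed.
- Cycloaddition (step 18): it is assumed that the (S)-configured oxazaborolidinium catalyst gives the enantiomer 25 drawn. If it gives the antipode, the (R)-catalyst is used.

## Route

Step 1
Reactants: 1 3-methylcyclohex-2-en-1-one
Product: 2 3-methylcyclohexa-1,3-dien-1-yl acetate
Conditions: isopropenyl acetate, TsOH·H2O (cat.), reflux, acetone distilled off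
Reagents that add atoms: isopropenyl acetate, CC(=C)OC(C)=O
Why: Acid-catalysed enol ester exchange under equilibrating conditions should give the linearly conjugated dienyl acetate, the endocyclic, more substituted diene being the stable isomer.

Step 2
Reactants: 2 3-methylcyclohexa-1,3-dien-1-yl acetate
Product: 3 rac-4-hydroxy-3-methylcyclohex-2-en-1-one
Conditions: mCPBA, dioxane–H2O, 0 °C → rt
Reagents that add atoms: mCPBA, OOC(=O)c1cccc(Cl)c1
Why: The peracid attacks the electron-rich γ,δ-double bond of the dienyl ester and the vinyl epoxide collapses with loss of the acetyl group to the γ-hydroxy enone (γ-oxidation of a dienol ester).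

Step 3
Reactants: 3 rac-4-hydroxy-3-methylcyclohex-2-en-1-one
Product: 4 (S)-4-hydroxy-3-methylcyclohex-2-en-1-one
Conditions: Amano lipase PS (Burkholderia cepacia lipase), vinyl acetate, t-BuOMe, 30 °C, to slightly more than half conversion; chromatography
Reagents that add atoms: none
Why: Lipase-catalysed kinetic resolution by enantioselective transesterification; by the usual size rule for secondary alcohols the (R)-alcohol should be acetylated and the (S)-alcohol should remain.

Step 4
Reactants: 4 (S)-4-hydroxy-3-methylcyclohex-2-en-1-one
Product: 5 (S)-4-(tert-butyldimethylsilyloxy)-3-methylcyclohex-2-en-1-one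
Conditions: TBSCl, imidazole, DMF, rt
Reagents that add atoms: TBSCl, CC(C)(C)[Si](C)(C)Cl
Why: Standard silylation of a secondary allylic alcohol; the bulky silyl ether is the group that directs the cuprate in step 6.

Step 5
Reactants: 6 5-bromo-2-methylpent-2-ene
Product: 7 4-methylpent-3-enylmagnesium bromide (titrated THF solution)
Conditions: Mg turnings, I2 (cat.), THF, 35 °C
Reagents that add atoms: magnesium, [Mg]
Why: Magnesium insertion into a primary homoallylic bromide (Grignard formation); the trisubstituted alkene is too remote to interfere.

Step 6
Reactants: 5 (S)-4-(tert-butyldimethylsilyloxy)-3-methylcyclohex-2-en-1-one; 7 4-methylpent-3-enylmagnesium bromide; 8 tert-butyl bromoacetate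
Product: 11 tert-butyl 2-[(1S,2S,3S)-3-(tert-butyldimethylsilyloxy)-2-methyl-2-(4-methylpent-3-enyl)-6-oxocyclohexyl]acetate, via trimethylsilyl enol ether 9 (not isolated), via lithium enolate 10 (not isolated)
Conditions: 7, CuBr·SMe2 (10 mol %), Me3SiCl, THF, −78 °C; Et3N, volatiles removed; MeLi, THF, 0 °C; 8, DMPU, −78 → −20 °C; then DBU (cat.), CH2Cl2, rt
Reagents that add atoms: none
Why: CuBr·SMe2 turns the Grignard reagent into a homoprenyl cuprate, and Me3SiCl accelerates its 1,4-addition to the β,β-disubstituted enone and traps the enolate as silyl enol ether 9. MeLi then cleaves the O–Si bond to the regiodefined lithium enolate 10, which displaces bromide from 8 at the α-carbon. The closest known reaction type is the one-flask cuprate conjugate addition–enolate alkylation of cyclohexenones, including β-methyl enones that give quaternary carbons. No ring is closed; two C–C bonds are formed on adjacent ring carbons. The quaternary stereocenter is controlled by the 4-silyloxy group, to which the cuprate adds anti, so that the oxygen and the homoprenyl chain end up trans as the trans ring fusion of rings A and B requires. The methine stereocenter is under thermodynamic control: the epimer with the acetate arm equatorial and cis to the axial methyl is the stable one, and the final exposure to DBU converges any axial epimer to it. The step needs 1,4- over 1,2-addition (secured by copper and Me3SiCl), C- over O-alkylation, and no proton transfer to the other α-carbon (secured by the reactive, non-enolisable-ester electrophile, DMPU and low temperature).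

Step 7
Reactants: 11 tert-butyl 2-[(1S,2S,3S)-3-(tert-butyldimethylsilyloxy)-2-methyl-2-(4-methylpent-3-enyl)-6-oxocyclohexyl]acetate
Product: 12 the (S)-epoxide of 11, tert-butyl 2-[(1S,2S,3S)-3-(tert-butyldimethylsilyloxy)-2-{2-[(2S)-3,3-dimethyloxiran-2-yl]ethyl}-2-methyl-6-oxocyclohexyl]acetate
Conditions: ent-Shi ketone (L-fructose-derived 1,2:4,5-di-O-isopropylidene-β-L-erythro-2,3-hexodiulo-2,6-pyranose, 30 mol %), Oxone (2KHSO5·KHSO4·K2SO4), K2CO3, Bu4NHSO4, MeCN–dimethoxymethane/aqueous Na2B4O7 buffer (pH 10.5), 0 °C
Reagents that add atoms: potassium peroxymonosulfate (active component of Oxone), [K+].[O-]S(=O)(=O)OO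
Why: Shi asymmetric epoxidation by the chiral dioxirane through a spiro transition state is selective for the trisubstituted alkene. The D-fructose-derived ketone gives the (R)-epoxide from R–CH=CMe2 alkenes, so its enantiomer is used to set the (S)-CH–O carbon that becomes the ring A carbinol. The pH 10.5 buffer holds back Baeyer–Villiger oxidation of the ring ketone.

Step 8
Reactants: 12 the (S)-epoxide of 11
Product: 13 tert-butyl 2-[(1S,2S,3S)-2-{2-[(2S)-3,3-dimethyloxiran-2-yl]ethyl}-3-hydroxy-2-methyl-6-oxocyclohexyl]acetate
Conditions: Bu4NF, AcOH (1 equiv), THF, 0 °C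
Reagents that add atoms: none
Why: Fluoride-mediated desilylation; buffering with acetic acid keeps the liberated alkoxide from opening the epoxide at its secondary carbon.

Step 9
Reactants: 13 the hydroxy epoxide
Product: 14 tert-butyl 2-[(3S,5aS,6S,9aS)-3-hydroxy-2,2,5a-trimethyl-7-oxodecahydro-1-benzoxepin-6-yl]acetate (trans-fused)
Conditions: (+)-camphorsulfonic acid (10 mol %), CH2Cl2, −20 → 0 °C
Reagents that add atoms: none
Why: Acid-catalysed intramolecular epoxide opening in the 7-endo mode: protonation places the positive charge on the tertiary epoxide carbon, which the equatorial ring B hydroxyl attacks. The (S)-CH–O bond is not touched and becomes the carbinol; the trans ring fusion follows from the anti relation of hydroxyl and chain set in step 6.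

Step 10
Reactants: 14 the oxepane keto ester
Product: 15 the 3-O-tert-butyldimethylsilyl ether of 14
Conditions: TBSOTf, 2,6-lutidine, CH2Cl2, −78 → 0 °C
Reagents that add atoms: TBSOTf, CC(C)(C)[Si](C)(C)OS(=O)(=O)C(F)(F)F
Why: Silyl triflate silylation of the hindered secondary alcohol, which would otherwise be oxidised in step 14 and fragment in step 16; with the hindered base at low temperature the ketone should not be enolised.

Step 11
Reactants: 15 the silyl ether of 14
Product: 16 the 7-methylidene analogue of 15 (C=CH2 in place of C=O, configurations unchanged)
Conditions: Ph3PCH3Br, KOt-Bu, toluene–THF, 0 → 60 °C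
Reagents that add atoms: methyltriphenylphosphonium bromide, C[P+](c1ccccc1)(c1ccccc1)c1ccccc1.[Br-]
Why: Wittig methylenation of the ketone; the tert-butyl ester is inert to the ylide, and any epimerisation of the α-methine can only lead to the stable equatorial epimer already present.

Step 12
Reactants: 16 the exocyclic alkene
Product: 17 the spiro-epoxide of 16 at C7 (epoxide oxygen equatorial, CH2 axial and syn to the axial 5a-methyl)
Conditions: mCPBA, NaHCO3, CH2Cl2, 0 °C
Reagents that add atoms: mCPBA, OOC(=O)c1cccc(Cl)c1
Why: Prilezhaev epoxidation of the 1,1-disubstituted alkene; the axial direction is blocked by the syn-axial quaternary methyl, so the peracid should approach equatorially and place the oxygen equatorial.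

Step 13
Reactants: 17 the spiro-epoxide
Product: 18 2-[(3S,5aS,6S,7S,9aS)-3-(tert-butyldimethylsilyloxy)-7-hydroxy-2,2,5a,7-tetramethyldecahydro-1-benzoxepin-6-yl]ethanol
Conditions: LiEt3BH (excess), THF, 0 °C → rt; aqueous NaOH work-up
Reagents that add atoms: none
Why: Hydride opens the epoxide at its CH2 carbon (SN2), which gives the axial methyl and the equatorial tertiary alcohol, the epimer that direct methyl addition to the ketone would not give. The same reagent reduces the tert-butyl ester to the primary alcohol.

Step 14
Reactants: 18 the diol
Product: 19 the trans-fused γ-lactone of 18 (ring B C7–O–C(=O)–CH2–C6)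
Conditions: TEMPO (10 mol %), PhI(OAc)2, CH2Cl2, rt
Reagents that add atoms: none
Why: Oxoammonium oxidation of the primary alcohol to the aldehyde, which closes with the tertiary hydroxyl to the lactol and is oxidised further to the lactone (oxidative lactonisation of a 1,4-diol); the two equatorial bonds allow the trans fusion.

Step 15
Reactants: 19 the lactone
Product: 20 the corresponding lactol (mixture of anomers)
Conditions: i-Bu2AlH, CH2Cl2, −78 °C
Reagents that add atoms: none
Why: Partial reduction of a lactone; the tetrahedral aluminium alkoxide is stable at −78 °C and gives the lactol on work-up.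

Step 16
Reactants: 20 the lactol
Product: 21 (3S,5aS,7S,9aS)-3-(tert-butyldimethylsilyloxy)-6-(iodomethyl)-2,2,5a,7-tetramethyldecahydro-1-benzoxepin-7-yl formate (ring B configurations as in 18)
Conditions: PhI(OAc)2, I2, cyclohexane–CH2Cl2, visible light, rt
Reagents that add atoms: iodine, II
Why: The lactol is converted into its hypoiodite, whose photolysis gives the alkoxy radical; β-scission expels the primary carbon radical and leaves the tertiary oxygen as a formate, and iodine traps the radical (alkoxy-radical β-fragmentation, a known reaction of trans-fused γ-lactols with this substitution pattern). The step removes the surplus carbon and protects the tertiary alcohol at once.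

Step 17
Reactants: 22 but-3-en-2-one
Product: 23 2-(triisopropylsilyloxy)buta-1,3-diene
Conditions: i-Pr3SiOTf, Et3N, Et2O, 0 °C
Reagents that add atoms: triisopropylsilyl triflate, CC(C)[Si](C(C)C)(C(C)C)OS(=O)(=O)C(F)(F)F
Why: Soft enolisation and O-silylation of the methyl ketone gives the 2-silyloxydiene; the bulky silyl group makes the diene robust toward the acidic catalyst of step 18.

Step 18
Reactants: 23 2-(triisopropylsilyloxy)buta-1,3-diene; 24 4,4-dimethylcyclohex-2-en-1-one
Product: 25 (4aR,8aS)-4,4-dimethyl-6-(triisopropylsilyloxy)-3,4,4a,5,8,8a-hexahydronaphthalen-1(2H)-one (cis-fused)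
Conditions: (S)-3,3-diphenyl-1-(2-methylphenyl)tetrahydropyrrolo[1,2-c][1,3,2]oxazaborole protonated with Tf2NH (20 mol %), CH2Cl2, −40 °C
Reagents that add atoms: none
Why: Enantioselective Diels–Alder reaction of a cyclic enone activated by a cationic chiral oxazaborolidine. The diene terminus next to the silyloxy carbon bonds to the enone β-carbon, suprafacial addition to the ring alkene gives the cis fusion, and the catalyst selects the enone face and so both stereocenters.

Step 19
Reactants: 25 the cycloadduct
Product: 26 the 1-methylidene analogue of 25 (C=CH2 in place of C=O)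
Conditions: Cp2TiMe2, toluene, 65 °C, dark
Reagents that add atoms: dimethyltitanocene, [CH3-].[CH3-].[Ti+4].c1cc[cH-]c1.c1cc[cH-]c1
Why: Petasis methylenation by the non-basic titanium methylidene converts the ketone next to the epimerisable ring-fusion methine without touching the cis fusion or the silyl enol ether.

Step 20
Reactants: 26 the methylidene silyl enol ether
Product: 27 cis-8,8-dimethyl-5-methylidene-4a,5,6,7,8,8a-hexahydronaphthalen-2(1H)-one
Conditions: Pd(OAc)2 (15 mol %), O2 (1 atm), DMSO, 60 °C
Reagents that add atoms: none
Why: Saegusa–Ito oxidation in its aerobic catalytic form: palladation of the silyl enol ether and β-hydride elimination give the enone regiospecifically on the side fixed by the cycloaddition. This double bond later blocks one α-side of the ketone.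

Step 21
Reactants: 27 the methylidene enone
Product: 28 the 5-spiro-epoxide of 27 (epoxide oxygen on the face of H-4a and H-8a)
Conditions: mCPBA, NaHCO3, CH2Cl2, 0 °C
Reagents that add atoms: mCPBA, OOC(=O)c1cccc(Cl)c1
Why: Prilezhaev epoxidation; the electron-poor enone double bond is inert, and the peracid should reach the exocyclic alkene from the convex face of the cis-fused bicycle, the side of the ring-fusion hydrogens.

Step 22
Reactants: 28 the epoxy enone
Product: 29 cis-5,8,8-trimethyl-1,2,4a,5,6,7,8,8a-octahydronaphthalene-2,5-diol (5-OH on the face of H-4a/H-8a; mixture of C2 epimers)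
Conditions: LiAlH4, THF, 0 °C → rt
Reagents that add atoms: none
Why: Hydride opens the epoxide at CH2 to the tertiary alcohol, with the hydroxyl on the convex face and the methyl on the concave face. The enone carbonyl is reduced 1,2 to the allylic alcohol, whose configuration does not matter.

Step 23
Reactants: 29 the allylic alcohol
Product: 30 (4aS,5S,8aR)-5-hydroxy-5,8,8-trimethyl-4a,5,6,7,8,8a-hexahydronaphthalen-2(1H)-one
Conditions: MnO2, CH2Cl2, rt
Reagents that add atoms: none
Why: Chemoselective oxidation of the allylic alcohol back to the enone; the tertiary alcohol cannot react.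

Step 24
Reactants: 30 the hydroxy enone
Product: 33 the 1-methylidene derivative of 30 (cross-conjugated dienone), via Mannich base 31 (not isolated), via trimethylammonium iodide 32 (not isolated)
Conditions: LiN(i-Pr)2 (2.2 equiv), THF, −78 °C; CH2=NMe2+ I− (Eschenmoser's salt); MeI, rt; aqueous NaHCO3; used at once
Reagents that add atoms: Eschenmoser's salt, C=[N+](C)C.[I-]
Why: Kinetic deprotonation of the enone can only occur at the single CH2 α to the carbonyl; a Mannich reaction with the iminium salt, N-methylation and E1cB elimination then give the exocyclic methylene (Mannich methylenation).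

Step 25
Reactants: 21 the iodomethyl formate; 33 the methylidene dienone
Product: 34 the Giese adduct: enone 30 carrying at C1 the 2-(ring B)ethyl chain of the left half, formate and silyl ether intact (mixture of C1 epimers)
Conditions: Bu3SnH (slow addition), AIBN, benzene, 80 °C, 33 in excess
Reagents that add atoms: none
Why: Giese reaction: the stannyl radical abstracts iodine and the nucleophilic primary radical adds to the unhindered CH2 terminus of the exocyclic enone much faster than to the β-substituted ring enone. The α-keto radical then takes hydrogen from the stannane; the configuration at that carbon is set in step 26.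

Step 26
Reactants: 34 the Giese adduct
Product: 36 the saturated ring C ketone with free tertiary hydroxyls on rings B and D, the linker chain at the α-carbon trans to the adjacent bond to ring D, via saturated keto formate 35 (not isolated)
Conditions: H2 (1 atm), palladium on carbon, EtOAc, rt; filtration; K2CO3, MeOH, rt
Reagents that add atoms: none
Why: Hydrogenation removes the ring C double bond that served as regiochemical block. Carbonate in methanol then cleaves the formate and equilibrates the α-methine to the epimer with the chain anti to the neighbouring gem-dimethyl carbon; the ring-fusion carbons are not enolisable and stay cis.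

Step 27
Reactants: 36 the keto diol
Product: 37 the bis(triethylsilyl) ether of 36 (both tertiary hydroxyls silylated)
Conditions: Et3SiOTf, 2,6-lutidine, CH2Cl2, −78 → −30 °C
Reagents that add atoms: triethylsilyl triflate, CC[Si](CC)(CC)OS(=O)(=O)C(F)(F)F
Why: Silyl triflate silylation of the two tertiary alcohols, so that the base and the triflating agent of step 28 meet no free hydroxyl.

Step 28
Reactants: 37 the fully silylated ketone
Product: 38 the enol triflate of 37 with the double bond toward the ring CH2 group
Conditions: KN(SiMe3)2, THF, −78 °C; PhNTf2, −78 → 0 °C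
Reagents that add atoms: N-phenylbis(trifluoromethanesulfonimide), FC(F)(F)S(=O)(=O)N(c1ccccc1)S(=O)(=O)C(F)(F)F
Why: Kinetic deprotonation takes the CH2 α-carbon in preference to the hindered methine, and O-sulfonylation of the enolate gives the less substituted enol triflate; the methine stereocenter is not touched.

Step 29
Reactants: 38 the enol triflate
Product: 39 the ring C alkene bearing the new vinylic methyl group (C(CH3)=CH), all three silyl ethers intact
Conditions: MeZnCl, Pd(PPh3)4 (5 mol %), THF, 50 °C
Reagents that add atoms: methylzinc chloride, C[Zn]Cl
Why: Negishi cross-coupling (oxidative addition of the enol triflate, transmetalation, reductive elimination) installs the methyl group without moving the double bond.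

Step 30
Reactants: 39 the silylated alkene
Product: 40 the triol with the trisubstituted ring C alkene (the target lacking OOH, double bond between C(CH3) and the ring CH)
Conditions: Bu4NF (excess), THF, 50 °C
Reagents that add atoms: none
Why: Fluoride cleaves the secondary tert-butyldimethylsilyl and both tertiary triethylsilyl ethers; it is done before the photooxygenation so that the hydroperoxide never meets fluoride or base.

Step 31
Reactants: 40 the triol alkene
Product: 41 target
Conditions: O2, tetraphenylporphyrin (cat.), visible light, CH2Cl2, −20 °C
Reagents that add atoms: dioxygen, O=O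
Why: Schenck ene reaction: singlet oxygen bonds to the CH terminus of the trisubstituted alkene and takes the allylic methine hydrogen on the same face, which moves the double bond into the tetrasubstituted position. That hydrogen lies on the face of the ring D bonds (step 26), so the OOH group should be delivered to that face, as the target requires.

## Compound list

1 | 3-methylcyclohex-2-en-1-one | CC1=CC(=O)CCC1 | starting material
2 | 3-methylcyclohexa-1,3-dien-1-yl acetate | CC(=O)OC1=CC(C)=CCC1 | intermediate
3 | rac-4-hydroxy-3-methylcyclohex-2-en-1-one | CC1=CC(=O)CCC1O | intermediate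
4 | (S)-4-hydroxy-3-methylcyclohex-2-en-1-one | CC1=CC(=O)CC[C@@H]1O | intermediate
5 | (S)-4-(tert-butyldimethylsilyloxy)-3-methylcyclohex-2-en-1-one | CC1=CC(=O)CC[C@@H]1O[Si](C)(C)C(C)(C)C | intermediate
6 | 5-bromo-2-methylpent-2-ene | CC(C)=CCCBr | starting material
7 | 4-methylpent-3-enylmagnesium bromide | CC(C)=CCC[Mg]Br | intermediate
8 | tert-butyl bromoacetate | CC(C)(C)OC(=O)CBr | starting material
9 | (3S,4S)-4-(tert-butyldimethylsilyloxy)-3-methyl-3-(4-methylpent-3-enyl)-1-(trimethylsilyloxy)cyclohex-1-ene | CC(C)=CCC[C@]1(C)[C@@H](O[Si](C)(C)C(C)(C)C)CCC(O[Si](C)(C)C)=C1 | intermediate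
10 | lithium enolate corresponding to 9 | CC(C)=CCC[C@]1(C)[C@@H](O[Si](C)(C)C(C)(C)C)CCC(O[Li])=C1 | intermediate
11 | tert-butyl 2-[(1S,2S,3S)-3-(tert-butyldimethylsilyloxy)-2-methyl-2-(4-methylpent-3-enyl)-6-oxocyclohexyl]acetate | CC(C)=CCC[C@]1(C)[C@@H](O[Si](C)(C)C(C)(C)C)CCC(=O)[C@H]1CC(=O)OC(C)(C)C | intermediate
12 | (S)-epoxide of 11 | CC1(C)O[C@H]1CC[C@]2(C)[C@@H](O[Si](C)(C)C(C)(C)C)CCC(=O)[C@H]2CC(=O)OC(C)(C)C | intermediate
13 | hydroxy epoxide (12 without the silyl group) | CC1(C)O[C@H]1CC[C@]2(C)[C@@H](O)CCC(=O)[C@H]2CC(=O)OC(C)(C)C | intermediate
14 | tert-butyl 2-[(3S,5aS,6S,9aS)-3-hydroxy-2,2,5a-trimethyl-7-oxodecahydro-1-benzoxepin-6-yl]acetate | CC(C)(C)OC(=O)C[C@H]2[C@]3(C)CC[C@H](O)C(C)(C)O[C@H]3CCC2=O | intermediate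
15 | 3-O-tert-butyldimethylsilyl ether of 14 | CC(C)(C)OC(=O)C[C@H]2[C@]3(C)CC[C@H](O[Si](C)(C)C(C)(C)C)C(C)(C)O[C@H]3CCC2=O | intermediate
16 | 7-methylidene analogue of 15 | CC(C)(C)OC(=O)C[C@H]2[C@]3(C)CC[C@H](O[Si](C)(C)C(C)(C)C)C(C)(C)O[C@H]3CCC2=C | intermediate
17 | 7-spiro-epoxide of 16 (oxygen equatorial) | CC(C)(C)OC(=O)C[C@H]2[C@]3(C)CC[C@H](O[Si](C)(C)C(C)(C)C)C(C)(C)O[C@H]3CC[C@]21OC1 | intermediate
18 | 2-[(3S,5aS,6S,7S,9aS)-3-(tert-butyldimethylsilyloxy)-7-hydroxy-2,2,5a,7-tetramethyldecahydro-1-benzoxepin-6-yl]ethanol | OCC[C@H]2[C@]3(C)CC[C@H](O[Si](C)(C)C(C)(C)C)C(C)(C)O[C@H]3CC[C@]2(C)O | intermediate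
19 | trans-fused γ-lactone of 18 | O=C1C[C@H]2[C@]3(C)CC[C@H](O[Si](C)(C)C(C)(C)C)C(C)(C)O[C@H]3CC[C@]2(C)O1 | intermediate
20 | lactol of 19 (anomers) | OC1C[C@H]2[C@]3(C)CC[C@H](O[Si](C)(C)C(C)(C)C)C(C)(C)O[C@H]3CC[C@]2(C)O1 | intermediate
21 | 3-(tert-butyldimethylsilyloxy)-6-(iodomethyl)-2,2,5a,7-tetramethyldecahydro-1-benzoxepin-7-yl formate | IC[C@H]2[C@]3(C)CC[C@H](O[Si](C)(C)C(C)(C)C)C(C)(C)O[C@H]3CC[C@]2(C)OC=O | intermediate
22 | but-3-en-2-one | CC(=O)C=C | starting material
23 | 2-(triisopropylsilyloxy)buta-1,3-diene | C=CC(=C)O[Si](C(C)C)(C(C)C)C(C)C | intermediate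
24 | 4,4-dimethylcyclohex-2-en-1-one | CC1(C)CCC(=O)C=C1 | starting material
25 | (4aR,8aS)-4,4-dimethyl-6-(triisopropylsilyloxy)-3,4,4a,5,8,8a-hexahydronaphthalen-1(2H)-one | CC(C)[Si](C(C)C)(C(C)C)OC=1C[C@@H]2[C@H](CC1)C(=O)CCC2(C)C | intermediate
26 | 1-methylidene analogue of 25 | CC(C)[Si](C(C)C)(C(C)C)OC=1C[C@@H]2[C@H](CC1)C(=C)CCC2(C)C | intermediate
27 | cis-8,8-dimethyl-5-methylidene-4a,5,6,7,8,8a-hexahydronaphthalen-2(1H)-one | O=C1C[C@@H]2[C@H](C=C1)C(=C)CCC2(C)C | intermediate
28 | 5-spiro-epoxide of 27 (oxygen on the convex face) | O=C1C[C@@H]2[C@H](C=C1)[C@@]3(OC3)CCC2(C)C | intermediate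
29 | cis-5,8,8-trimethyl-1,2,4a,5,6,7,8,8a-octahydronaphthalene-2,5-diol (C2 epimers) | OC1C[C@@H]2[C@H](C=C1)[C@@](C)(O)CCC2(C)C | intermediate
30 | (4aS,5S,8aR)-5-hydroxy-5,8,8-trimethyl-4a,5,6,7,8,8a-hexahydronaphthalen-2(1H)-one | O=C1C[C@@H]2[C@H](C=C1)[C@@](C)(O)CCC2(C)C | intermediate
31 | 1-(dimethylaminomethyl) derivative of 30 (Mannich base) | O=C1C(CN(C)C)[C@@H]2[C@H](C=C1)[C@@](C)(O)CCC2(C)C | intermediate
32 | trimethylammonium iodide of 31 | O=C1C(C[N+](C)(C)C)[C@@H]2[C@H](C=C1)[C@@](C)(O)CCC2(C)C.[I-] | intermediate
33 | 1-methylidene derivative of 30 | O=C1C(=C)[C@@H]2[C@H](C=C1)[C@@](C)(O)CCC2(C)C | intermediate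
34 | Giese adduct (ring C enone, formate, C1 epimers) | O=C1C(CC[C@H]3[C@]4(C)CC[C@H](O[Si](C)(C)C(C)(C)C)C(C)(C)O[C@H]4CC[C@]3(C)OC=O)[C@@H]2[C@H](C=C1)[C@@](C)(O)CCC2(C)C | intermediate
35 | saturated keto formate | O=C1C(CC[C@H]3[C@]4(C)CC[C@H](O[Si](C)(C)C(C)(C)C)C(C)(C)O[C@H]4CC[C@]3(C)OC=O)[C@@H]2[C@H](CC1)[C@@](C)(O)CCC2(C)C | intermediate
36 | saturated keto diol, α-chain trans to the ring D bond | O=C1[C@H](CC[C@H]3[C@]4(C)CC[C@H](O[Si](C)(C)C(C)(C)C)C(C)(C)O[C@H]4CC[C@]3(C)O)[C@@H]2[C@H](CC1)[C@@](C)(O)CCC2(C)C | intermediate
37 | bis(triethylsilyl) ether of 36 | O=C1[C@H](CC[C@H]3[C@]4(C)CC[C@H](O[Si](C)(C)C(C)(C)C)C(C)(C)O[C@H]4CC[C@]3(C)O[Si](CC)(CC)CC)[C@@H]2[C@H](CC1)[C@@](C)(O[Si](CC)(CC)CC)CCC2(C)C | intermediate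
38 | enol triflate of 37 | FC(F)(F)S(=O)(=O)OC=1[C@H](CC[C@H]3[C@]4(C)CC[C@H](O[Si](C)(C)C(C)(C)C)C(C)(C)O[C@H]4CC[C@]3(C)O[Si](CC)(CC)CC)[C@@H]2[C@H](CC1)[C@@](C)(O[Si](CC)(CC)CC)CCC2(C)C | intermediate
39 | methylated, silylated ring C alkene | CC=1[C@H](CC[C@H]3[C@]4(C)CC[C@H](O[Si](C)(C)C(C)(C)C)C(C)(C)O[C@H]4CC[C@]3(C)O[Si](CC)(CC)CC)[C@@H]2[C@H](CC1)[C@@](C)(O[Si](CC)(CC)CC)CCC2(C)C | intermediate
40 | triol with trisubstituted ring C alkene | CC=1[C@H](CC[C@H]3[C@]4(C)CC[C@H](O)C(C)(C)O[C@H]4CC[C@]3(C)O)[C@@H]2[C@H](CC1)[C@@](C)(O)CCC2(C)C | intermediate
41 | target | CC1=C(CC[C@H]2[C@]3(C)CC[C@H](O)C(C)(C)O[C@H]3CC[C@]2(C)O)[C@@H]2[C@H](C[C@H]1OO)[C@@](C)(O)CCC2(C)C | target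

## Step count and least certain steps

Total: 31 steps. Longest linear sequence: 22 steps (steps 1–4, 6–16 and 25–31). The Grignard reagent (step 5) and the right half (steps 17–24, eight steps) are made in parallel.

Step 6 (key step). The alkylation is the weak part. The enolate carbon sits next to a fresh quaternary carbon, so SN2 attack on 8 may be slower than proton transfer between the enolate and the product or the bromoacetate; that would give recovered simple ketone, alkylation at the other α-carbon or O-alkylation. Fallback: setting out from enolate 10, the electrophile is changed from an alkyl halide to an aldehyde. Addition to tert-butyl glyoxylate at −78 °C should give the aldol adduct tert-butyl 2-hydroxy-2-(2-oxocyclohexyl)acetate derivative F1. Mesylation and elimination with Et3N/DBU give the alkylidene keto ester F2, and reduction of this ene-1,4-dicarbonyl unit with Zn in AcOH returns to 11, the α-methine again settling in the equatorial configuration.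

Step 9. The ring closure may take the 6-exo course, the hydroxyl attacking the secondary epoxide carbon to give a tetrahydropyran with a hydroxy-isopropyl side chain; alternatively the opened tertiary cation may undergo a hydride shift to a ketone. Both follow from the normal kinetic preference for the smaller ring and from the cationic character needed for the endo mode. Fallback: setting out from 12, the epoxide is isomerised with Me3SiOTf and DBU (then K2CO3 in MeOH to remove the trimethylsilyl groups) to the isopropenyl carbinol F3, which keeps the (S)-C–O bond. Bu4NF gives the diol F4. Alkoxymercuration with Hg(OCOCF3)2 must then place the ring B oxygen on the tertiary carbon and the metal on the terminal CH2 (organomercurial F5); reduction of the C–Hg bond with Bu3SnH returns to 14.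

Step 18. The β-carbon of 24 is neopentyl-like. The cycloaddition may therefore be slow, so that protodesilylation of 23 by the acidic catalyst or an unselective background reaction erodes yield and enantiomeric purity. Fallback: the racemate of 25 is made with Me2AlCl as promoter and reduced with NaBH4 from the convex face. The racemic alcohol is resolved by lipase-catalysed acetylation (vinyl acetate), which is assumed to leave the wanted alcohol F6 and to convert its antipode into the acetate F7. Dess–Martin oxidation of F6 returns to 25.

Step 25. The stannane may reduce the primary radical before it adds; the exocyclic dienone 33 may dimerise or polymerise at 80 °C; and the radical may abstract the formyl hydrogen intramolecularly. All three would lower the amount of coupled product. Fallback: the radical is generated oxidatively instead. Setting out from lactone 19, saponification with KOH gives the potassium hydroxy carboxylate F8. Irradiation with blue light in DMF in the presence of Ir[dF(CF3)ppy]2(dtbbpy)PF6, K2HPO4 and 33 should give, by decarboxylative conjugate addition, the adduct with free tertiary hydroxyl F9. F9 is hydrogenated and equilibrated as in step 26 and comes back at 36.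

Step 31. This is the least secure step after the key step. Singlet oxygen can also abstract a hydrogen from the vinylic methyl group or from the ring CH2 group, which would give the exocyclic-alkene or the tertiary hydroperoxide. The methine hydrogen that must be abstracted is axial only in the less populated ring-flipped conformer of the cis-octalin, and the face that must be attacked is the more hindered one. A regioisomeric mixture, or delivery of oxygen to the wrong face, is therefore the likely failure. Fallback: the oxygen is introduced by enolate chemistry and the O–O bond by displacement. Setting out from 37, the kinetic triethylsilyl enol ether (LiN(SiMe3)2, Et3SiCl) is oxidised with mCPBA/NaHCO3 (Rubottom oxidation, expected anti to the axial ring D carbon) to the α-silyloxy ketone F10. Enolisation away from the oxygenated carbon with KN(SiMe3)2 and PhNTf2 gives the tetrasubstituted enol triflate F11. Negishi methylation as in step 29 gives the silylated allylic ether F12, and Bu4NF gives the tetraol with the epimeric allylic hydroxyl F13. Selective sulfonylation of the allylic alcohol (MsCl, Et3N, −78 °C) gives the allylic mesylate F14, and displacement with anhydrous H2O2 in Et2O at low temperature, with inversion, comes back at 41.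

## Further compounds

F1 | step 6 | tert-butyl 2-hydroxy-2-[(2S,3S)-3-(tert-butyldimethylsilyloxy)-2-methyl-2-(4-methylpent-3-enyl)-6-oxocyclohexyl]acetate (aldol adduct) | CC(C)=CCC[C@]1(C)[C@@H](O[Si](C)(C)C(C)(C)C)CCC(=O)C1C(O)C(=O)OC(C)(C)C
F2 | step 6 | tert-butyl 2-[(2S,3S)-3-(tert-butyldimethylsilyloxy)-2-methyl-2-(4-methylpent-3-enyl)-6-oxocyclohexylidene]acetate | CC(C)=CCC[C@]1(C)[C@@H](O[Si](C)(C)C(C)(C)C)CCC(=O)C1=CC(=O)OC(C)(C)C
F3 | step 9 | isopropenyl carbinol from 12: tert-butyl 2-[(1S,2S,3S)-3-(tert-butyldimethylsilyloxy)-2-[(3S)-3-hydroxy-4-methylpent-4-enyl]-2-methyl-6-oxocyclohexyl]acetate | C=C(C)[C@@H](O)CC[C@]2(C)[C@@H](O[Si](C)(C)C(C)(C)C)CCC(=O)[C@H]2CC(=O)OC(C)(C)C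
F4 | step 9 | desilylated diol of F3 | C=C(C)[C@@H](O)CC[C@]2(C)[C@@H](O)CCC(=O)[C@H]2CC(=O)OC(C)(C)C
F5 | step 9 | oxepane organomercurial (2-CH2HgOCOCF3 in place of one 2-methyl of 14) | CC(C)(C)OC(=O)C[C@H]2[C@]3(C)CC[C@H](O)C(C)(C[Hg]OC(=O)C(F)(F)F)O[C@H]3CCC2=O
F6 | step 18 | (1R,4aR,8aS)-4,4-dimethyl-6-(triisopropylsilyloxy)-1,2,3,4,4a,5,8,8a-octahydronaphthalen-1-ol (wanted enantiomer of the alcohol) | CC(C)[Si](C(C)C)(C(C)C)OC=1C[C@@H]2[C@H](CC1)[C@H](O)CCC2(C)C
F7 | step 18 | acetate of the enantiomeric alcohol | CC(C)[Si](C(C)C)(C(C)C)OC=1C[C@H]2[C@@H](CC1)[C@@H](OC(C)=O)CCC2(C)C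
F8 | step 25 | potassium 2-[(3S,5aS,6S,7S,9aS)-3-(tert-butyldimethylsilyloxy)-7-hydroxy-2,2,5a,7-tetramethyldecahydro-1-benzoxepin-6-yl]acetate | [K+].[O-]C(=O)C[C@H]2[C@]3(C)CC[C@H](O[Si](C)(C)C(C)(C)C)C(C)(C)O[C@H]3CC[C@]2(C)O
F9 | step 25 | Giese adduct with free ring B tertiary hydroxyl (34 without the formyl group) | O=C1C(CC[C@H]3[C@]4(C)CC[C@H](O[Si](C)(C)C(C)(C)C)C(C)(C)O[C@H]4CC[C@]3(C)O)[C@@H]2[C@H](C=C1)[C@@](C)(O)CCC2(C)C
F10 | step 31 | α-(triethylsilyloxy) ketone from 37 (oxygen at the ring CH2 carbon, anti to the ring D bonds) | O=C1[C@H](CC[C@H]3[C@]4(C)CC[C@H](O[Si](C)(C)C(C)(C)C)C(C)(C)O[C@H]4CC[C@]3(C)O[Si](CC)(CC)CC)[C@@H]2[C@H](C[C@@H]1O[Si](CC)(CC)CC)[C@@](C)(O[Si](CC)(CC)CC)CCC2(C)C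
F11 | step 31 | tetrasubstituted enol triflate of F10 | FC(F)(F)S(=O)(=O)OC1=C(CC[C@H]3[C@]4(C)CC[C@H](O[Si](C)(C)C(C)(C)C)C(C)(C)O[C@H]4CC[C@]3(C)O[Si](CC)(CC)CC)[C@@H]2[C@H](C[C@@H]1O[Si](CC)(CC)CC)[C@@](C)(O[Si](CC)(CC)CC)CCC2(C)C
F12 | step 31 | methylated tetrasubstituted alkene, fully silylated | CC1=C(CC[C@H]3[C@]4(C)CC[C@H](O[Si](C)(C)C(C)(C)C)C(C)(C)O[C@H]4CC[C@]3(C)O[Si](CC)(CC)CC)[C@@H]2[C@H](C[C@@H]1O[Si](CC)(CC)CC)[C@@](C)(O[Si](CC)(CC)CC)CCC2(C)C
F13 | step 31 | tetraol with allylic hydroxyl epimeric to the OOH carbon of 41 | CC1=C(CC[C@H]2[C@]3(C)CC[C@H](O)C(C)(C)O[C@H]3CC[C@]2(C)O)[C@@H]2[C@H](C[C@@H]1O)[C@@](C)(O)CCC2(C)C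
F14 | step 31 | allylic mesylate of F13 | CC1=C(CC[C@H]2[C@]3(C)CC[C@H](O)C(C)(C)O[C@H]3CC[C@]2(C)O)[C@@H]2[C@H](C[C@@H]1OS(C)(=O)=O)[C@@](C)(O)CCC2(C)C
A1 | alternative 1 | trans-fused 2,2-dimethyloxepene ketone (rings A and B) | O=C1CCC[C@@H]2OC(C)(C)C=CC[C@@]12C
A2 | alternative 1 | 2-allyl-2-methyl-3-(2-methylbut-3-en-2-yloxy)cyclohexanone (metathesis precursor) | O=C1CCC[C@H](OC(C)(C)C=C)[C@@]1(C)CC=C
A3 | alternative 2 | cis-fused silyloxy octalone (rings C and D) | CC1=C[C@@H]2[C@H](C[C@H]1O[Si](C)(C)C(C)(C)C)C(=O)CCC2(C)C
A4 | alternative 2 | (7E,9E)-10-(tert-butyldimethylsilyloxy)-6,6,9-trimethyldeca-1,7,9-trien-3-one | C=CC(=O)CCC(C)(C)/C=C/C(C)=C/O[Si](C)(C)C(C)(C)C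
A5 | alternative 3 | cis-decalin ketone with gem-dimethyl quaternary carbon and silyloxymethyl arm | O=C1CC[C@@H]2[C@@](C)(O[Si](C)(C)C)CCC(C)(C)[C@@H]2[C@H]1CO[Si](C)(C)C(C)(C)C
A6 | alternative 3 | 2-(tert-butyldimethylsilyloxymethyl)-4-[5-methyl-2-(trimethylsilyloxy)hex-5-en-2-yl]cyclohex-2-en-1-one | O=C1CC[C@H]([C@@](C)(O[Si](C)(C)C)CCC(C)=C)C=C1CO[Si](C)(C)C(C)(C)C
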